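**Plan**

1. The last cut is the O–Si bond of a TIPS ether on the catechol ring (ring B). The cut before it, the key one, is the bond from quinone C2 to the ether oxygen of the meta-phenylene ring (ring C); it opens the 18-membered ring.
2. Feature used: this oxygen sits on quinone C2, which is β to the C4 carbonyl (C3 carries the CH2CH2 bridge to the para-phenylene ring A). The C2–O bond is therefore a vinylogous ester, and the seco compound is a 2-bromo-3-alkyl-1,4-benzoquinone with a free ring-C phenol.
3. Further cuts: bromoquinone back to a 2-bromo-1,4-dimethoxyarene (CAN), both ArCH2–CH2Ar bonds (Wittig, then reduction), and the A–O–B diaryl ether (SNAr on 4-fluorobenzonitrile).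
4. Forward: SNAr joins A and B; Wittig and hydrogenation add ring C; Wittig and diimide add the bromodimethoxyarene; CAN, then acid, unveil bromoquinone and phenol; the only ring made, the macrocycle, closes in the penultimate step; desilylation ends the route.
5. Stereochemistry: none to set. The target has no stereocentre, and the E/Z mixtures of the two stilbenes vanish on reduction.

Key step: step 15

Remark: the target SMILES carries no stereodescriptor and marchantinquinone is taken to have no stable stereogenic element, so the constitution alone defines the compound. Stilbene intermediates are written without alkene geometry because E/Z mixtures are carried on.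

**Route**

Step 1
Reactants: 1 2-bromo-1,4-dimethoxybenzene
Product: 3 2-bromo-3,6-dimethoxybenzaldehyde, via (2-bromo-3,6-dimethoxyphenyl)lithium 2 (not isolated)
Conditions: LDA, THF, −78 °C; DMF, −78 °C → rt; aq. NH4Cl
Reagents that add atoms: N,N-dimethylformamide, CN(C)C=O
Why: Directed ortho-metalation with LDA removes the most acidic ring proton, the one flanked by bromine and a methoxy group, at a temperature where the ortho-bromoaryllithium does not collapse to the aryne, and DMF formylates it.

Step 2
Reactants: 3 2-bromo-3,6-dimethoxybenzaldehyde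
Product: 4 (2-bromo-3,6-dimethoxyphenyl)methanol
Conditions: NaBH4, MeOH/THF, 0 °C
Reagents that add atoms: none
Why: Borohydride reduction of an aryl aldehyde leaves the aryl bromide and the methyl ethers untouched.

Step 3
Reactants: 4 (2-bromo-3,6-dimethoxyphenyl)methanol
Product: 5 [(2-bromo-3,6-dimethoxyphenyl)methyl]triphenylphosphonium bromide
Conditions: PPh3·HBr, MeCN, reflux
Reagents that add atoms: triphenylphosphine hydrobromide, Br.c1ccc(cc1)P(c1ccccc1)c1ccccc1
Why: An electron-rich benzylic alcohol should be converted by triphenylphosphine hydrobromide into the phosphonium salt in one operation (substitution via the benzylic bromide or cation).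

Step 4
Reactants: 6 3-hydroxybenzyl alcohol
Product: 7 [(3-hydroxyphenyl)methyl]triphenylphosphonium bromide
Conditions: PPh3·HBr, MeCN, reflux
Reagents that add atoms: triphenylphosphine hydrobromide, Br.c1ccc(cc1)P(c1ccccc1)c1ccccc1
Why: The same alcohol-to-phosphonium substitution takes place at the benzylic position only, the phenol being inert to the reagent.

Step 5
Reactants: 8 3,4-dihydroxybenzaldehyde
Product: 9 4-(benzyloxy)-3-hydroxybenzaldehyde
Conditions: BnCl, NaHCO3, NaI (cat.), DMF, 40 °C
Reagents that add atoms: benzyl chloride, ClCc1ccccc1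
Why: In this Williamson etherification the weak base ionises only the 4-hydroxyl, which is para to the formyl group and the more acidic one, so benzylation is regioselective and the 3-hydroxyl stays free.

Step 6
Reactants: 9 4-(benzyloxy)-3-hydroxybenzaldehyde; 10 4-fluorobenzonitrile
Product: 11 4-[2-(benzyloxy)-5-formylphenoxy]benzonitrile
Conditions: K2CO3, DMF, 110 °C
Reagents that add atoms: none
Why: The phenoxide displaces fluoride para to the cyano group (SNAr), and the nitrile serves as a latent aldehyde so that the two ends of the A–O–B unit stay distinguishable.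

Step 7
Reactants: 11 4-[2-(benzyloxy)-5-formylphenoxy]benzonitrile; 7 [(3-hydroxyphenyl)methyl]triphenylphosphonium bromide
Product: 14 4-{2-(benzyloxy)-5-[2-(3-(methoxymethoxy)phenyl)ethenyl]phenoxy}benzonitrile (E/Z mixture), via potassium 3-[(triphenylphosphoranylidene)methyl]phenoxide 12 (not isolated), via potassium 3-{2-[4-(benzyloxy)-3-(4-cyanophenoxy)phenyl]ethenyl}phenoxide 13 (not isolated)
Conditions: 7, KOtBu (2 equiv per 7), THF, 0 °C; 11, 0 °C → rt; then MOMCl, 0 °C → rt
Reagents that add atoms: chloromethyl methyl ether, COCCl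
Why: Two equivalents of base turn the hydroxybenzyl salt into the phenoxide ylide, whose Wittig reaction with the aldehyde spares the nitrile, and the phenoxide left in the flask is capped as the MOM ether by O-alkylation; alkene geometry is irrelevant.

Step 8
Reactants: 14 4-{2-(benzyloxy)-5-[2-(3-(methoxymethoxy)phenyl)ethenyl]phenoxy}benzonitrile
Product: 15 4-{2-hydroxy-5-[2-(3-(methoxymethoxy)phenyl)ethyl]phenoxy}benzonitrile
Conditions: H2 (1 atm), 10% Pd/C, EtOAc, rt
Reagents that add atoms: none
Why: Catalytic hydrogenation, placed before bromine enters, saturates the stilbene and hydrogenolyses the benzyl ether, while the aryl nitrile and the MOM acetal react far more slowly under neutral conditions.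

Step 9
Reactants: 15 4-{2-hydroxy-5-[2-(3-(methoxymethoxy)phenyl)ethyl]phenoxy}benzonitrile
Product: 16 4-{5-[2-(3-(methoxymethoxy)phenyl)ethyl]-2-[(triisopropylsilyl)oxy]phenoxy}benzonitrile
Conditions: TIPSCl, imidazole, DMF, rt
Reagents that add atoms: triisopropylsilyl chloride, CC(C)[Si](Cl)(C(C)C)C(C)C
Why: Silylation of the only free phenol installs a group that is stable to base, acid and cerium(IV) and makes ring B less electron-rich than an alkyl ether would.

Step 10
Reactants: 16 4-{5-[2-(3-(methoxymethoxy)phenyl)ethyl]-2-[(triisopropylsilyl)oxy]phenoxy}benzonitrile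
Product: 18 4-{5-[2-(3-(methoxymethoxy)phenyl)ethyl]-2-[(triisopropylsilyl)oxy]phenoxy}benzaldehyde, via the N-(diisobutylalumanyl)imine of that aldehyde 17 (not isolated)
Conditions: DIBAL-H, toluene, −78 °C; then aq. Rochelle salt and dilute citric acid, 0 °C
Reagents that add atoms: water, O
Why: DIBAL-H reduces the nitrile only as far as the aluminium imine, which hydrolyses to the aldehyde on mild aqueous work-up without loss of the silyl ether or the acetal.

Step 11
Reactants: 18 4-{5-[2-(3-(methoxymethoxy)phenyl)ethyl]-2-[(triisopropylsilyl)oxy]phenoxy}benzaldehyde; 5 [(2-bromo-3,6-dimethoxyphenyl)methyl]triphenylphosphonium bromide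
Product: 20 2-bromo-1,4-dimethoxy-3-[2-(4-{5-[2-(3-(methoxymethoxy)phenyl)ethyl]-2-[(triisopropylsilyl)oxy]phenoxy}phenyl)ethenyl]benzene (E/Z mixture), via [(2-bromo-3,6-dimethoxyphenyl)methylidene]triphenylphosphorane 19 (not isolated)
Conditions: 5, NaHMDS, THF, 0 °C; then 18, 0 °C → rt
Reagents that add atoms: none
Why: In this Wittig olefination a non-nucleophilic amide base forms the semi-stabilised ylide without bromine–metal exchange, and the ylide should add to the unhindered aldehyde.

Step 12
Reactants: 20 2-bromo-1,4-dimethoxy-3-[2-(4-{5-[2-(3-(methoxymethoxy)phenyl)ethyl]-2-[(triisopropylsilyl)oxy]phenoxy}phenyl)ethenyl]benzene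
Product: 21 2-bromo-1,4-dimethoxy-3-[2-(4-{5-[2-(3-(methoxymethoxy)phenyl)ethyl]-2-[(triisopropylsilyl)oxy]phenoxy}phenyl)ethyl]benzene
Conditions: TsNHNH2, NaOAc, DME/H2O, reflux
Reagents that add atoms: none
Why: Diimide reduction transfers H2 to the alkene in a concerted way and cannot hydrogenolyse the aryl bromide, the silyl ether or the acetal.

Step 13
Reactants: 21 2-bromo-1,4-dimethoxy-3-[2-(4-{5-[2-(3-(methoxymethoxy)phenyl)ethyl]-2-[(triisopropylsilyl)oxy]phenoxy}phenyl)ethyl]benzene
Product: 22 2-bromo-3-[2-(4-{5-[2-(3-(methoxymethoxy)phenyl)ethyl]-2-[(triisopropylsilyl)oxy]phenoxy}phenyl)ethyl]cyclohexa-2,5-diene-1,4-dione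
Conditions: CAN (2.5 equiv), MeCN/H2O, 0 °C
Reagents that add atoms: water, O
Why: In this CAN oxidative demethylation the para-dimethoxyarene is the ring most easily oxidised, its radical cation takes up water and loses two methanol to give the quinone, and the silyloxy/aryloxy and MOM-ether rings are harder to oxidise while the nucleophilic phenol is still masked.

Step 14
Reactants: 22 2-bromo-3-[2-(4-{5-[2-(3-(methoxymethoxy)phenyl)ethyl]-2-[(triisopropylsilyl)oxy]phenoxy}phenyl)ethyl]cyclohexa-2,5-diene-1,4-dione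
Product: 23 2-bromo-3-[2-(4-{5-[2-(3-hydroxyphenyl)ethyl]-2-[(triisopropylsilyl)oxy]phenoxy}phenyl)ethyl]cyclohexa-2,5-diene-1,4-dione
Conditions: TFA, CH2Cl2, 0 °C → rt
Reagents that add atoms: none
Why: Acidolysis of the aryl MOM acetal by a non-nucleophilic acid should spare the bromoquinone and the aryl TIPS ether.

Step 15
Reactants: 23 2-bromo-3-[2-(4-{5-[2-(3-hydroxyphenyl)ethyl]-2-[(triisopropylsilyl)oxy]phenoxy}phenyl)ethyl]cyclohexa-2,5-diene-1,4-dione
Product: 24 marchantinquinone triisopropylsilyl ether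
Conditions: Cs2CO3 (2 equiv), dry degassed MeCN, rt, 23 added by syringe pump over 12 h (final ≤1 mM), Ar, dark
Reagents that add atoms: none
Why: The ring-C phenoxide adds in oxa-Michael fashion to quinone C2, the bromine-bearing carbon β to the C4 carbonyl, and the resulting bromo enolate expels bromide, so the quinone returns with no change of oxidation state (addition–elimination, vinylic substitution). The closest known reaction type is the intermolecular substitution of 2-halo-1,4-quinones by phenoxides under carbonate bases. The 18-membered ring closes in an 18-endo-trig sense, since the attacked C2=C3 bond lies inside the new ring, and closure is favoured by the three rigid arene units of the chain and by slow addition at high dilution. No stereocentre is formed. The step needs site selectivity on the quinone and ring closure over oligomerisation: attack at C2 gives the smallest ring and is the only addition made irreversible by loss of a leaving group, C3 carries the bridge so cine substitution is impossible, and adducts at C5 or C6 would need larger rings and can revert. The catechol oxygen is held as the TIPS ether, and the vinylogous ester product is less electrophilic than the bromoquinone.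

Step 16
Reactants: 24 marchantinquinone triisopropylsilyl ether
Product: 25 marchantinquinone
Conditions: HF·pyridine, THF, 0 °C → rt
Reagents that add atoms: none
Why: Fluoride-driven desilylation under acidic conditions, where fluoride is a poor carbon nucleophile, should cleave the aryl O–Si bond without attacking the aryloxyquinone.

**Compound list**

1 | 2-bromo-1,4-dimethoxybenzene | COc1ccc(OC)c(Br)c1 | starting material
2 | (2-bromo-3,6-dimethoxyphenyl)lithium | [Li]c1c(Br)c(OC)ccc1OC | intermediate
3 | 2-bromo-3,6-dimethoxybenzaldehyde | COc1ccc(OC)c(Br)c1C=O | intermediate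
4 | (2-bromo-3,6-dimethoxyphenyl)methanol | COc1ccc(OC)c(Br)c1CO | intermediate
5 | [(2-bromo-3,6-dimethoxyphenyl)methyl]triphenylphosphonium bromide | COc1ccc(OC)c(Br)c1C[P+](c1ccccc1)(c1ccccc1)c1ccccc1.[Br-] | intermediate
6 | 3-hydroxybenzyl alcohol | OCc1cccc(O)c1 | starting material
7 | [(3-hydroxyphenyl)methyl]triphenylphosphonium bromide | Oc1cccc(C[P+](c2ccccc2)(c2ccccc2)c2ccccc2)c1.[Br-] | intermediate
8 | 3,4-dihydroxybenzaldehyde | O=Cc1ccc(O)c(O)c1 | starting material
9 | 4-(benzyloxy)-3-hydroxybenzaldehyde | O=Cc1ccc(OCc2ccccc2)c(O)c1 | intermediate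
10 | 4-fluorobenzonitrile | N#Cc1ccc(F)cc1 | starting material
11 | 4-[2-(benzyloxy)-5-formylphenoxy]benzonitrile | N#Cc1ccc(Oc2cc(C=O)ccc2OCc2ccccc2)cc1 | intermediate
12 | potassium 3-[(triphenylphosphoranylidene)methyl]phenoxide | [K+].[O-]c1cccc(C=P(c2ccccc2)(c2ccccc2)c2ccccc2)c1 | intermediate
13 | potassium 3-{2-[4-(benzyloxy)-3-(4-cyanophenoxy)phenyl]ethenyl}phenoxide (E/Z mixture) | [K+].[O-]c1cccc(C=Cc2ccc(OCc3ccccc3)c(Oc3ccc(C#N)cc3)c2)c1 | intermediate
14 | 4-{2-(benzyloxy)-5-[2-(3-(methoxymethoxy)phenyl)ethenyl]phenoxy}benzonitrile (E/Z mixture) | COCOc1cccc(C=Cc2ccc(OCc3ccccc3)c(Oc3ccc(C#N)cc3)c2)c1 | intermediate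
15 | 4-{2-hydroxy-5-[2-(3-(methoxymethoxy)phenyl)ethyl]phenoxy}benzonitrile | COCOc1cccc(CCc2ccc(O)c(Oc3ccc(C#N)cc3)c2)c1 | intermediate
16 | 4-{5-[2-(3-(methoxymethoxy)phenyl)ethyl]-2-[(triisopropylsilyl)oxy]phenoxy}benzonitrile | COCOc1cccc(CCc2ccc(O[Si](C(C)C)(C(C)C)C(C)C)c(Oc3ccc(C#N)cc3)c2)c1 | intermediate
17 | N-(diisobutylalumanyl)imine of aldehyde 18 | COCOc1cccc(CCc2ccc(O[Si](C(C)C)(C(C)C)C(C)C)c(Oc3ccc(C=N[Al](CC(C)C)CC(C)C)cc3)c2)c1 | intermediate
18 | 4-{5-[2-(3-(methoxymethoxy)phenyl)ethyl]-2-[(triisopropylsilyl)oxy]phenoxy}benzaldehyde | COCOc1cccc(CCc2ccc(O[Si](C(C)C)(C(C)C)C(C)C)c(Oc3ccc(C=O)cc3)c2)c1 | intermediate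
19 | [(2-bromo-3,6-dimethoxyphenyl)methylidene]triphenylphosphorane | COc1ccc(OC)c(Br)c1C=P(c1ccccc1)(c1ccccc1)c1ccccc1 | intermediate
20 | 2-bromo-1,4-dimethoxy-3-[2-(4-{5-[2-(3-(methoxymethoxy)phenyl)ethyl]-2-[(triisopropylsilyl)oxy]phenoxy}phenyl)ethenyl]benzene (E/Z mixture) | COCOc1cccc(CCc2ccc(O[Si](C(C)C)(C(C)C)C(C)C)c(Oc3ccc(C=Cc4c(Br)c(OC)ccc4OC)cc3)c2)c1 | intermediate
21 | 2-bromo-1,4-dimethoxy-3-[2-(4-{5-[2-(3-(methoxymethoxy)phenyl)ethyl]-2-[(triisopropylsilyl)oxy]phenoxy}phenyl)ethyl]benzene | COCOc1cccc(CCc2ccc(O[Si](C(C)C)(C(C)C)C(C)C)c(Oc3ccc(CCc4c(Br)c(OC)ccc4OC)cc3)c2)c1 | intermediate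
22 | seco bromoquinone MOM ether: 2-bromo-3-[2-(4-{5-[2-(3-(methoxymethoxy)phenyl)ethyl]-2-[(triisopropylsilyl)oxy]phenoxy}phenyl)ethyl]cyclohexa-2,5-diene-1,4-dione | O=C1C=CC(=O)C(Br)=C1CCc1ccc(cc1)Oc1cc(ccc1O[Si](C(C)C)(C(C)C)C(C)C)CCc1cccc(OCOC)c1 | intermediate
23 | seco bromoquinone phenol: 2-bromo-3-[2-(4-{5-[2-(3-hydroxyphenyl)ethyl]-2-[(triisopropylsilyl)oxy]phenoxy}phenyl)ethyl]cyclohexa-2,5-diene-1,4-dione | O=C1C=CC(=O)C(Br)=C1CCc1ccc(cc1)Oc1cc(ccc1O[Si](C(C)C)(C(C)C)C(C)C)CCc1cccc(O)c1 | intermediate
24 | marchantinquinone triisopropylsilyl ether | O=C1C=CC(=O)C2=C1CCc1ccc(cc1)Oc1cc(ccc1O[Si](C(C)C)(C(C)C)C(C)C)CCc1cccc(c1)O2 | intermediate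
25 | marchantinquinone | O=C1C=CC(=O)C2=C1CCc1ccc(cc1)Oc1cc(ccc1O)CCc1cccc(c1)O2 | target

**Totals and risks**

Total step count: 16. Longest linear sequence: 12 steps (8 to 25, steps 5–16).

Most likely to fail, 1: step 15. The phenoxide may react between molecules (oligomers), or add at the unsubstituted C5/C6 and then enolise to a hydroquinone that enters redox exchange; the bromoquinone may also degrade under base, or the silyl group may be lost. Fallback: close the ring as an aryl ether before the quinone exists, setting out from 21. Acidolysis of the MOM acetal (TFA, CH2Cl2) should give 3-{2-[3-(4-{2-(2-bromo-3,6-dimethoxyphenyl)ethyl}phenoxy)-4-(triisopropylsilyloxy)phenyl]ethyl}phenol F1. Intramolecular palladium-catalysed C–O coupling of its phenol with the aryl bromide (Pd(OAc)2, t-BuXPhos, K3PO4, toluene, 100 °C, high dilution) should give the macrocyclic hydroquinone dimethyl ether F2. CAN oxidation of F2, whose trioxygenated ring is now by far the most electron-rich, should give the quinone and rejoin the route at 24.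

Most likely to fail, 2: step 13. Cerium(IV) may also oxidise rings B or C or a benzylic position, or the acidic medium may strip the MOM group and expose a phenol to the oxidant, so that mass balance is lost. Fallback: carry the hydroquinone as acetals so that no strong oxidant is needed, setting out from 18.
- Commercial 2-bromohydroquinone with MOMCl and DIPEA should give 2-bromo-1,4-bis(methoxymethoxy)benzene F3.
- LDA at −78 °C should give [2-bromo-3,6-bis(methoxymethoxy)phenyl]lithium F4, and DMF then 2-bromo-3,6-bis(methoxymethoxy)benzaldehyde F5.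
- NaBH4 should give [2-bromo-3,6-bis(methoxymethoxy)phenyl]methanol F6, and CBr4/PPh3 the benzylic bromide 2-bromo-3-(bromomethyl)-1,4-bis(methoxymethoxy)benzene F7.
- PPh3 in toluene should give {[2-bromo-3,6-bis(methoxymethoxy)phenyl]methyl}triphenylphosphonium bromide F8.
- NaHMDS should give the ylide {[2-bromo-3,6-bis(methoxymethoxy)phenyl]methylidene}triphenylphosphorane F9, which with 18 should give the stilbene F10; diimide should reduce it to the tris-MOM bibenzyl F11.
- TFA in CH2Cl2 should remove all three acetals and leave the silyl ether, giving the bromohydroquinone phenol F12.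
- Ag2O in ether, which oxidises a hydroquinone but not a simple phenol, should then give the quinone and rejoin the route at 23.

Most likely to fail, 3: step 7. The phenoxide-bearing phosphonium betaine may be poorly soluble, so that ylide formation and olefination stall. Capping in the flask may also be incomplete, leaving a free ring-C phenol that would later be silylated together with the catechol oxygen. Fallback: bring ring C in already protected, setting out from 11. Commercial 3-hydroxybenzaldehyde with MOMCl and K2CO3 should give 3-(methoxymethoxy)benzaldehyde F13. NaBH4 should give [3-(methoxymethoxy)phenyl]methanol F14, CBr4/PPh3 the bromide 1-(bromomethyl)-3-(methoxymethoxy)benzene F15, and PPh3 the salt {[3-(methoxymethoxy)phenyl]methyl}triphenylphosphonium bromide F16. One equivalent of KOtBu should give the ylide {[3-(methoxymethoxy)phenyl]methylidene}triphenylphosphorane F17, whose Wittig reaction with 11 rejoins the route at 14.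

**Further compounds**

F1 | step 15 | 3-{2-[3-(4-{2-(2-bromo-3,6-dimethoxyphenyl)ethyl}phenoxy)-4-(triisopropylsilyloxy)phenyl]ethyl}phenol | Oc1cccc(CCc2ccc(O[Si](C(C)C)(C(C)C)C(C)C)c(Oc3ccc(CCc4c(Br)c(OC)ccc4OC)cc3)c2)c1
F2 | step 15 | macrocyclic hydroquinone dimethyl ether of marchantinquinone triisopropylsilyl ether | COc1ccc(OC)c2c1CCc1ccc(cc1)Oc1cc(ccc1O[Si](C(C)C)(C(C)C)C(C)C)CCc1cccc(c1)O2
F3 | step 13 | 2-bromo-1,4-bis(methoxymethoxy)benzene | COCOc1ccc(OCOC)c(Br)c1
F4 | step 13 | [2-bromo-3,6-bis(methoxymethoxy)phenyl]lithium | [Li]c1c(Br)c(OCOC)ccc1OCOC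
F5 | step 13 | 2-bromo-3,6-bis(methoxymethoxy)benzaldehyde | COCOc1ccc(OCOC)c(Br)c1C=O
F6 | step 13 | [2-bromo-3,6-bis(methoxymethoxy)phenyl]methanol | COCOc1ccc(OCOC)c(Br)c1CO
F7 | step 13 | 2-bromo-3-(bromomethyl)-1,4-bis(methoxymethoxy)benzene | COCOc1ccc(OCOC)c(Br)c1CBr
F8 | step 13 | {[2-bromo-3,6-bis(methoxymethoxy)phenyl]methyl}triphenylphosphonium bromide | COCOc1ccc(OCOC)c(Br)c1C[P+](c1ccccc1)(c1ccccc1)c1ccccc1.[Br-]
F9 | step 13 | {[2-bromo-3,6-bis(methoxymethoxy)phenyl]methylidene}triphenylphosphorane | COCOc1ccc(OCOC)c(Br)c1C=P(c1ccccc1)(c1ccccc1)c1ccccc1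
F10 | step 13 | 2-bromo-1,4-bis(methoxymethoxy)-3-[2-(4-{5-[2-(3-(methoxymethoxy)phenyl)ethyl]-2-[(triisopropylsilyl)oxy]phenoxy}phenyl)ethenyl]benzene (E/Z mixture) | COCOc1cccc(CCc2ccc(O[Si](C(C)C)(C(C)C)C(C)C)c(Oc3ccc(C=Cc4c(Br)c(OCOC)ccc4OCOC)cc3)c2)c1
F11 | step 13 | 2-bromo-1,4-bis(methoxymethoxy)-3-[2-(4-{5-[2-(3-(methoxymethoxy)phenyl)ethyl]-2-[(triisopropylsilyl)oxy]phenoxy}phenyl)ethyl]benzene | COCOc1cccc(CCc2ccc(O[Si](C(C)C)(C(C)C)C(C)C)c(Oc3ccc(CCc4c(Br)c(OCOC)ccc4OCOC)cc3)c2)c1
F12 | step 13 | 2-bromo-3-[2-(4-{5-[2-(3-hydroxyphenyl)ethyl]-2-[(triisopropylsilyl)oxy]phenoxy}phenyl)ethyl]benzene-1,4-diol | Oc1cccc(CCc2ccc(O[Si](C(C)C)(C(C)C)C(C)C)c(Oc3ccc(CCc4c(Br)c(O)ccc4O)cc3)c2)c1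
F13 | step 7 | 3-(methoxymethoxy)benzaldehyde | COCOc1cccc(C=O)c1
F14 | step 7 | [3-(methoxymethoxy)phenyl]methanol | COCOc1cccc(CO)c1
F15 | step 7 | 1-(bromomethyl)-3-(methoxymethoxy)benzene | COCOc1cccc(CBr)c1
F16 | step 7 | {[3-(methoxymethoxy)phenyl]methyl}triphenylphosphonium bromide | COCOc1cccc(C[P+](c2ccccc2)(c2ccccc2)c2ccccc2)c1.[Br-]
F17 | step 7 | {[3-(methoxymethoxy)phenyl]methylidene}triphenylphosphorane | COCOc1cccc(C=P(c2ccccc2)(c2ccccc2)c2ccccc2)c1
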